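**Retrosynthetic overview**
- The target is unmasked from its 5‑O‑MOM ether; the 1,2‑diketone comes from Riley oxidation of the CH2 of a deoxybenzoin.
- The deoxybenzoin comes from a β‑keto ester (decarboxylation), itself from a β‑hydroxy ester. The key C–C bond (the future CO–CO bond) is made by an intermolecular aldol addition of the lithium enolate of methyl 4‑methoxyphenylacetate to a chromene‑6‑carbaldehyde.
- The chromene aldehyde comes from an aryl 1,1‑dimethylpropargyl ether (Claisen rearrangement / oxa‑6π closure), made from isovanillin by O‑propargylation, Baeyer–Villiger oxidation, ortho‑formylation and MOM protection.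
- Ring order: both benzene rings are bought; the pyran ring is the only ring formed (step 5).

Assumption: dielsianone has no stereocentre, so there is no enantiomer to control; the two stereocentres created in the aldol step are formed as a mixture and are both erased later.

**Step 1**
Reactants: 1 isovanillin (3‑hydroxy‑4‑methoxybenzaldehyde); 2 3‑chloro‑3‑methylbut‑1‑yne
Product: 3 4‑methoxy‑3‑[(2‑methylbut‑3‑yn‑2‑yl)oxy]benzaldehyde
Conditions: K2CO3, KI (cat.), CuI (cat.), acetone, reflux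
Reagents that add atoms: none
Why: Copper‑assisted Williamson‑type O‑alkylation of the phenoxide with the tertiary propargylic chloride gives the aryl 1,1‑dimethylpropargyl ether, and the aldehyde and methyl ether are inert.

**Step 2**
Reactants: 3 4‑methoxy‑3‑[(2‑methylbut‑3‑yn‑2‑yl)oxy]benzaldehyde
Product: 5 4‑methoxy‑3‑[(2‑methylbut‑3‑yn‑2‑yl)oxy]phenol, via aryl formate 4 (not isolated)
Conditions: mCPBA, CH2Cl2, 0 °C → rt; then K2CO3 (cat.), MeOH, rt
Reagents that add atoms: mCPBA, O=C(OO)c1cccc(Cl)c1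
Why: Baeyer–Villiger (Dakin‑type) oxidation in which the electron‑rich aryl group (para‑OMe) migrates to give the formate, which is methanolysed to the phenol while the alkyne is untouched by the peracid.

**Step 3**
Reactants: 5 4‑methoxy‑3‑[(2‑methylbut‑3‑yn‑2‑yl)oxy]phenol
Product: 7 2‑hydroxy‑5‑methoxy‑4‑[(2‑methylbut‑3‑yn‑2‑yl)oxy]benzaldehyde, via salicyl alcohol 6 (not isolated)
Conditions: MgCl2, Et3N, (CH2O)n, THF, 65 °C; aq. HCl work‑up
Reagents that add atoms: paraformaldehyde (as formaldehyde), C=O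
Why: Magnesium‑phenoxide‑directed ortho‑formylation (Casnati–Skattebøl) can only reach C6, because C2 is buried between the two oxygens and the para position carries OMe, and the hydroxymethyl intermediate is oxidised by a second formaldehyde through Oppenauer‑type hydride transfer.

**Step 4**
Reactants: 7 2‑hydroxy‑5‑methoxy‑4‑[(2‑methylbut‑3‑yn‑2‑yl)oxy]benzaldehyde
Product: 8 5‑methoxy‑2‑(methoxymethoxy)‑4‑[(2‑methylbut‑3‑yn‑2‑yl)oxy]benzaldehyde
Conditions: NaH, MOMCl, THF/DMF, 0 °C → rt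
Reagents that add atoms: chloromethyl methyl ether (MOMCl), COCCl
Why: Williamson O‑alkylation of the sodium phenoxide masks the 2‑OH, so that only the 4‑oxygen can close the pyran ring in step 5 and the phenol is protected from LDA, DMP and SeO2 later.

**Step 5**
Reactants: 8 5‑methoxy‑2‑(methoxymethoxy)‑4‑[(2‑methylbut‑3‑yn‑2‑yl)oxy]benzaldehyde
Product: 11 8‑methoxy‑5‑(methoxymethoxy)‑2,2‑dimethyl‑2H‑chromene‑6‑carbaldehyde, via allenylphenol 9 (not isolated), via ortho‑quinone methide 10 (not isolated)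
Conditions: DMF, 150 °C (sealed tube)
Reagents that add atoms: none
Why: Aromatic propargyl Claisen rearrangement to the only free ortho carbon (C3, since C5 bears OMe), tautomerisation, 1,5‑H shift and oxa‑6π electrocyclisation give the 2,2‑dimethyl‑2H‑chromene with unambiguous regiochemistry.

**Step 6**
Reactants: 11 8‑methoxy‑5‑(methoxymethoxy)‑2,2‑dimethyl‑2H‑chromene‑6‑carbaldehyde; 12 methyl 4‑methoxyphenylacetate
Product: 14 methyl 3‑hydroxy‑3‑[8‑methoxy‑5‑(methoxymethoxy)‑2,2‑dimethyl‑2H‑chromen‑6‑yl]‑2‑(4‑methoxyphenyl)propanoate (racemic syn/anti mixture), via lithium enolate 13 (not isolated)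
Conditions: 12, LDA, THF, −78 °C; then 11, −78 °C; sat. NH4Cl at −78 °C
Reagents that add atoms: none
Why: Intermolecular aldol addition of the preformed lithium ester enolate to the non‑enolisable aryl aldehyde forms the future CO–CO bond, and the two new stereocentres are formed unselectively on purpose because both are destroyed in steps 7–9.

**Step 7**
Reactants: 14 methyl 3‑hydroxy‑3‑[8‑methoxy‑5‑(methoxymethoxy)‑2,2‑dimethyl‑2H‑chromen‑6‑yl]‑2‑(4‑methoxyphenyl)propanoate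
Product: 15 methyl 3‑[8‑methoxy‑5‑(methoxymethoxy)‑2,2‑dimethyl‑2H‑chromen‑6‑yl]‑2‑(4‑methoxyphenyl)‑3‑oxopropanoate (racemic)
Conditions: Dess–Martin periodinane (1.2 equiv), CH2Cl2, 0 °C → rt
Reagents that add atoms: none
Why: Dess–Martin oxidation converts the benzylic secondary alcohol into the β‑keto ester under near‑neutral conditions that spare the MOM ether, the chromene alkene and the electron‑rich arenes.

**Step 8**
Reactants: 15 methyl 3‑[8‑methoxy‑5‑(methoxymethoxy)‑2,2‑dimethyl‑2H‑chromen‑6‑yl]‑2‑(4‑methoxyphenyl)‑3‑oxopropanoate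
Product: 16 1‑[8‑methoxy‑5‑(methoxymethoxy)‑2,2‑dimethyl‑2H‑chromen‑6‑yl]‑2‑(4‑methoxyphenyl)ethan‑1‑one
Conditions: LiCl, H2O (2 equiv), DMSO, 140 °C
Reagents that add atoms: none
Why: Krapcho dealkoxycarbonylation (chloride SN2 demethylation, then loss of CO2 from the β‑keto carboxylate) gives the deoxybenzoin under neutral conditions and removes the last stereocentre.

**Step 9**
Reactants: 16 1‑[8‑methoxy‑5‑(methoxymethoxy)‑2,2‑dimethyl‑2H‑chromen‑6‑yl]‑2‑(4‑methoxyphenyl)ethan‑1‑one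
Product: 17 1‑[8‑methoxy‑5‑(methoxymethoxy)‑2,2‑dimethyl‑2H‑chromen‑6‑yl]‑2‑(4‑methoxyphenyl)ethane‑1,2‑dione
Conditions: SeO2 (1.5 equiv), pyridine, 90 °C
Reagents that add atoms: selenium dioxide, O=[Se]=O
Why: Riley oxidation turns the doubly activated methylene (α to the ketone and benzylic) into the 1,2‑diketone, the chromene alkene has no allylic C–H to compete, and pyridine keeps the medium non‑acidic for the MOM ether.

**Step 10**
Reactants: 17 1‑[8‑methoxy‑5‑(methoxymethoxy)‑2,2‑dimethyl‑2H‑chromen‑6‑yl]‑2‑(4‑methoxyphenyl)ethane‑1,2‑dione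
Product: 18 dielsianone, 1‑(5‑hydroxy‑8‑methoxy‑2,2‑dimethyl‑2H‑chromen‑6‑yl)‑2‑(4‑methoxyphenyl)ethane‑1,2‑dione
Conditions: 3 M aq. HCl, THF, 40 °C
Reagents that add atoms: none
Why: Acid‑catalysed acetal hydrolysis of the MOM ether, assisted by the ortho carbonyl, frees the chelated phenol under conditions mild enough for the 2,2‑dimethylchromene and the diketone, and the target has no stereocentre to set.

**Compound list**
1 | isovanillin (3‑hydroxy‑4‑methoxybenzaldehyde) | COc1ccc(C=O)cc1O | starting material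
2 | 3‑chloro‑3‑methylbut‑1‑yne | C#CC(C)(C)Cl | starting material
3 | 4‑methoxy‑3‑[(2‑methylbut‑3‑yn‑2‑yl)oxy]benzaldehyde | COc1ccc(C=O)cc1OC(C)(C)C#C | intermediate
4 | 4‑methoxy‑3‑[(2‑methylbut‑3‑yn‑2‑yl)oxy]phenyl formate | COc1ccc(OC=O)cc1OC(C)(C)C#C | intermediate
5 | 4‑methoxy‑3‑[(2‑methylbut‑3‑yn‑2‑yl)oxy]phenol | COc1ccc(O)cc1OC(C)(C)C#C | intermediate
6 | 2‑(hydroxymethyl)‑4‑methoxy‑5‑[(2‑methylbut‑3‑yn‑2‑yl)oxy]phenol (formed as its magnesium salt) | COc1cc(CO)c(O)cc1OC(C)(C)C#C | intermediate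
7 | 2‑hydroxy‑5‑methoxy‑4‑[(2‑methylbut‑3‑yn‑2‑yl)oxy]benzaldehyde | COc1cc(C=O)c(O)cc1OC(C)(C)C#C | intermediate
8 | 5‑methoxy‑2‑(methoxymethoxy)‑4‑[(2‑methylbut‑3‑yn‑2‑yl)oxy]benzaldehyde | COCOc1cc(OC(C)(C)C#C)c(OC)cc1C=O | intermediate
9 | 4‑hydroxy‑5‑methoxy‑2‑(methoxymethoxy)‑3‑(3‑methylbuta‑1,2‑dien‑1‑yl)benzaldehyde | COCOc1c(C=C=C(C)C)c(O)c(OC)cc1C=O | intermediate
10 | (3Z)‑5‑methoxy‑2‑(methoxymethoxy)‑3‑(3‑methylbut‑2‑en‑1‑ylidene)‑4‑oxocyclohexa‑1,5‑diene‑1‑carbaldehyde | COCOC1=C(C=O)C=C(OC)C(=O)/C1=C\C=C(C)C | intermediate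
11 | 8‑methoxy‑5‑(methoxymethoxy)‑2,2‑dimethyl‑2H‑chromene‑6‑carbaldehyde | COCOc1c(C=O)cc(OC)c2c1C=CC(C)(C)O2 | intermediate
12 | methyl 4‑methoxyphenylacetate | COC(=O)Cc1ccc(OC)cc1 | starting material
13 | lithium enolate of methyl 4‑methoxyphenylacetate (geometry immaterial) | COC(O[Li])=Cc1ccc(OC)cc1 | intermediate
14 | methyl 3‑hydroxy‑3‑[8‑methoxy‑5‑(methoxymethoxy)‑2,2‑dimethyl‑2H‑chromen‑6‑yl]‑2‑(4‑methoxyphenyl)propanoate (racemic syn/anti mixture) | COCOc1c(C(O)C(C(=O)OC)c3ccc(OC)cc3)cc(OC)c2c1C=CC(C)(C)O2 | intermediate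
15 | methyl 3‑[8‑methoxy‑5‑(methoxymethoxy)‑2,2‑dimethyl‑2H‑chromen‑6‑yl]‑2‑(4‑methoxyphenyl)‑3‑oxopropanoate (racemic) | COCOc1c(C(=O)C(C(=O)OC)c3ccc(OC)cc3)cc(OC)c2c1C=CC(C)(C)O2 | intermediate
16 | 1‑[8‑methoxy‑5‑(methoxymethoxy)‑2,2‑dimethyl‑2H‑chromen‑6‑yl]‑2‑(4‑methoxyphenyl)ethan‑1‑one | COCOc1c(C(=O)Cc3ccc(OC)cc3)cc(OC)c2c1C=CC(C)(C)O2 | intermediate
17 | 1‑[8‑methoxy‑5‑(methoxymethoxy)‑2,2‑dimethyl‑2H‑chromen‑6‑yl]‑2‑(4‑methoxyphenyl)ethane‑1,2‑dione | COCOc1c(C(=O)C(=O)c3ccc(OC)cc3)cc(OC)c2c1C=CC(C)(C)O2 | intermediate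
18 | dielsianone (achiral) | COc1ccc(C(=O)C(=O)c2cc(OC)c3c(c2O)C=CC(C)(C)O3)cc1 | target

**Totals**
Total step count: 10. Longest linear sequence: 10 steps (1 → 18); 2 and 12 are bought.

**Three steps most likely to fail**

Step 6 (aldol addition). The electron‑rich benzylic aldolate may revert (retro‑aldol) or the addition may stall. The fallback sets out from 11 and moves the aldehyde to the acid oxidation level. Pinnick oxidation (NaClO2, NaH2PO4, 2‑methyl‑2‑butene, t‑BuOH/H2O) gives 8‑methoxy‑5‑(methoxymethoxy)‑2,2‑dimethyl‑2H‑chromene‑6‑carboxylic acid F1. Carbonyldiimidazole in THF converts it into the acyl imidazole F2. F2 is added at −78 °C to 2.2 equiv of the lithium enolate 13 (made from 12 with LiHMDS) in a crossed Claisen condensation. This gives the β‑keto ester directly and comes back to the route at 15, so step 7 is not needed.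

Step 8 (Krapcho decarboxylation). Hot LiCl/DMSO may cause retro‑Claisen cleavage or partial loss of the MOM group. The fallback sets out from 11 and avoids the ester altogether. An Ivanov‑type aldol addition of the dianion of commercial 4‑methoxyphenylacetic acid (2 equiv LDA, THF, −78 → 0 °C) to 11 gives the β‑hydroxy acid F3 as a diastereomer mixture. Dess–Martin oxidation in CH2Cl2 gives the β‑keto acid F4, which is not isolated and decarboxylates on warming to 40 °C. The fallback comes back to the route at 16.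

Step 9 (Riley oxidation). SeO2 may attack the electron‑rich substrate unselectively or give incomplete conversion. The fallback sets out from 16 and splits the oxidation into two steps. Enolisation with KHMDS (THF, −78 °C) and hydroxylation with 2‑(phenylsulfonyl)‑3‑phenyloxaziridine gives the benzoin F5, 2‑hydroxy‑1‑[8‑methoxy‑5‑(methoxymethoxy)‑2,2‑dimethyl‑2H‑chromen‑6‑yl]‑2‑(4‑methoxyphenyl)ethan‑1‑one. Dess–Martin oxidation of F5 gives the diketone and comes back to the route at 17.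

**Further compounds**
F1 | step 6 | 8‑methoxy‑5‑(methoxymethoxy)‑2,2‑dimethyl‑2H‑chromene‑6‑carboxylic acid | COCOc1c(C(=O)O)cc(OC)c2c1C=CC(C)(C)O2
F2 | step 6 | (1H‑imidazol‑1‑yl)[8‑methoxy‑5‑(methoxymethoxy)‑2,2‑dimethyl‑2H‑chromen‑6‑yl]methanone | COCOc1c(C(=O)n3ccnc3)cc(OC)c2c1C=CC(C)(C)O2
F3 | step 8 | 3‑hydroxy‑3‑[8‑methoxy‑5‑(methoxymethoxy)‑2,2‑dimethyl‑2H‑chromen‑6‑yl]‑2‑(4‑methoxyphenyl)propanoic acid (racemic syn/anti mixture) | COCOc1c(C(O)C(C(=O)O)c3ccc(OC)cc3)cc(OC)c2c1C=CC(C)(C)O2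
F4 | step 8 | 3‑[8‑methoxy‑5‑(methoxymethoxy)‑2,2‑dimethyl‑2H‑chromen‑6‑yl]‑2‑(4‑methoxyphenyl)‑3‑oxopropanoic acid (racemic) | COCOc1c(C(=O)C(C(=O)O)c3ccc(OC)cc3)cc(OC)c2c1C=CC(C)(C)O2
F5 | step 9 | 2‑hydroxy‑1‑[8‑methoxy‑5‑(methoxymethoxy)‑2,2‑dimethyl‑2H‑chromen‑6‑yl]‑2‑(4‑methoxyphenyl)ethan‑1‑one (racemic) | COCOc1c(C(=O)C(O)c3ccc(OC)cc3)cc(OC)c2c1C=CC(C)(C)O2
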